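**Retrosynthetic overview**

1. The C3–C1′ biaryl bond joins ring A (C3, para to the ring A OH) to ring B (C1′). It lies between the ring B oxygen on C6′ and the ring A methyl carbon on C4. Tying these two atoms together as O–C(=O) gives a six-membered lactone (benzo[c]chromen-6-one 19), and C1′ is the only hydrogen-bearing position ortho to the ring B oxygen.
2. 24 ⇐ 19: hydride opening of the lactone, reduction of the freed CH2OH to the C4 methyl, O-demethylation.
3. 19 ⇐ 18: palladium-catalysed intramolecular C–H arylation of the aryl 2-bromobenzoate, which forms the biaryl bond and closes the lactone ring.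
4. 18 ⇐ acid 9 (from methyl 4-formyl-3-methoxybenzoate 1, (S) center by asymmetric hydrovinylation) + (S)-curcuphenol 17 (from (S)-citronellal 10 and methyl vinyl ketone 11).
5. Ring order: ring A is bought as an arene; ring B is built as a cyclohexenone (step 8) and aromatized (step 11); the lactone ring is closed in step 13 and reopened in step 14.

Key step: step 13

**Assumptions**

- The target SMILES gives no configuration for the C3–C1′ axis (ortho groups CH3/H and CH3/OH). The axis is treated as not configurationally fixed, so the lactone is opened with an achiral hydride.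
- Both antipodes of the phosphoramidite ligand of step 3 are available. The antipode that gives the (S)-alkene is to be identified in a calibration run (chiral HPLC against the racemate, and correlation of a curcuphenol sample made by the same catalyst with citronellal-derived 17).

**Route**

Step 1
Reactants: 1 methyl 4-formyl-3-methoxybenzoate
Product: 2 methyl 2-bromo-4-formyl-5-methoxybenzoate
Conditions: NBS (1.1 equiv), conc. H2SO4/CF3CO2H, 0 °C → rt
Reagents that add atoms: N-bromosuccinimide, O=C1CCC(=O)N1Br
Why: Electrophilic aromatic bromination; the methoxy group directs to its para position, which is also meta to the formyl group, and the strongly acidic medium should let NBS brominate the twice-deactivated ring.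

Step 2
Reactants: 2 methyl 2-bromo-4-formyl-5-methoxybenzoate
Product: 3 methyl 2-bromo-4-ethenyl-5-methoxybenzoate
Conditions: Ph3PCH3Br, NaN(SiMe3)2, THF, 0 °C; then 2, 0 °C → rt
Reagents that add atoms: methyltriphenylphosphonium bromide, C[P+](c1ccccc1)(c1ccccc1)c1ccccc1.[Br-]
Why: Wittig methylenation of the aryl aldehyde; the non-stabilized ylide should react with the aldehyde far faster than with the methyl ester, and the aryl bromide is inert.

Step 3
Reactants: 3 methyl 2-bromo-4-ethenyl-5-methoxybenzoate
Product: 4 methyl 2-bromo-4-[(2S)-but-3-en-2-yl]-5-methoxybenzoate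
Conditions: [(η3-C3H5)NiBr]2 (1 mol %), BINOL-derived N,N-bis(1-phenylethyl)phosphoramidite (2 mol %, antipode giving (S)), Na[B(3,5-(CF3)2C6H3)4] (2 mol %), C2H4 (1 atm), CH2Cl2, −70 °C
Reagents that add atoms: ethylene, C=C
Why: Nickel-catalysed asymmetric hydrovinylation; a cationic nickel hydride adds to the vinylarene to give an η3-benzyl species, ethylene inserts at the benzylic carbon and β-hydride elimination releases the 3-arylbut-1-ene, the chiral phosphoramidite on nickel setting the (S) center under catalyst control, and since no low-valent nickel is involved the aryl bromide should survive.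

Step 4
Reactants: 4 methyl 2-bromo-4-[(2S)-but-3-en-2-yl]-5-methoxybenzoate
Product: 6 methyl 2-bromo-4-[(2S)-4-hydroxybutan-2-yl]-5-methoxybenzoate, via B-alkyl-9-BBN adduct 5 (not isolated)
Conditions: 9-BBN, THF, 0 °C → rt; then 30% H2O2, aq NaOAc, 0 °C → rt
Reagents that add atoms: hydrogen peroxide, OO
Why: Hydroboration–oxidation; 9-BBN places boron on the terminal carbon of the monosubstituted alkene without reducing the ester, and buffered peroxide replaces boron by OH while the benzylic center is untouched.

Step 5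
Reactants: 6 methyl 2-bromo-4-[(2S)-4-hydroxybutan-2-yl]-5-methoxybenzoate
Product: 7 methyl 2-bromo-5-methoxy-4-[(2S)-4-oxobutan-2-yl]benzoate
Conditions: Dess–Martin periodinane, NaHCO3, CH2Cl2, 0 °C → rt
Reagents that add atoms: none
Why: Dess–Martin oxidation of the primary alcohol to the aldehyde under buffered conditions; the stereocenter is β to the new carbonyl and cannot epimerize.

Step 6
Reactants: 7 methyl 2-bromo-5-methoxy-4-[(2S)-4-oxobutan-2-yl]benzoate
Product: 8 methyl 2-bromo-5-methoxy-4-[(2S)-6-methylhept-5-en-2-yl]benzoate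
Conditions: i-PrPPh3I (1.3 equiv), n-BuLi (1.2 equiv), THF, 0 °C; then 7, −78 °C → rt
Reagents that add atoms: isopropyltriphenylphosphonium iodide, CC(C)[P+](c1ccccc1)(c1ccccc1)c1ccccc1.[I-]
Why: Wittig olefination with the isopropylidene ylide installs the trisubstituted alkene terminus; the salt is kept in excess so that no free n-BuLi meets the ester or the aryl bromide.

Step 7
Reactants: 8 methyl 2-bromo-5-methoxy-4-[(2S)-6-methylhept-5-en-2-yl]benzoate
Product: 9 2-bromo-5-methoxy-4-[(2S)-6-methylhept-5-en-2-yl]benzoic acid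
Conditions: LiOH·H2O, THF/MeOH/H2O, 40 °C; then 1 M HCl, 0 °C (pH 3)
Reagents that add atoms: lithium hydroxide, [Li+].[OH-]
Why: Saponification of the methyl benzoate by acyl–oxygen hydrolysis; alkene, aryl bromide and aryl ether are inert to aqueous LiOH and to a brief cold acidification.

Step 8
Reactants: 10 (S)-citronellal; 11 methyl vinyl ketone
Product: 13 4-[(2S)-6-methylhept-5-en-2-yl]cyclohex-2-en-1-one, via keto aldehyde 12 (not isolated)
Conditions: Et2NH (0.3 equiv), neat, rt; then aq KOH, n-Bu4NOH (cat.), THF/Et2O, reflux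
Reagents that add atoms: none
Why: Robinson annulation (amine-catalysed enamine Michael addition of the aldehyde α-carbon to the enone, then intramolecular aldol condensation of the methyl ketone onto the aldehyde); the citronellal stereocenter is β to the carbonyl and is carried through, while the new ring center forms as both epimers and is removed at the aromatization.

Step 9
Reactants: 13 4-[(2S)-6-methylhept-5-en-2-yl]cyclohex-2-en-1-one
Product: 14 1-methyl-4-[(2S)-6-methylhept-5-en-2-yl]cyclohex-2-en-1-ol
Conditions: MeLi, Et2O, −78 °C; then H2O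
Reagents that add atoms: methyllithium, [Li]C
Why: 1,2-Addition of methyllithium to the enone carbonyl gives the tertiary allylic alcohol; the diastereomer mixture is used as such because the carbinol carbon becomes sp2 in the next step.

Step 10
Reactants: 14 1-methyl-4-[(2S)-6-methylhept-5-en-2-yl]cyclohex-2-en-1-ol
Product: 15 3-methyl-6-[(2S)-6-methylhept-5-en-2-yl]cyclohex-2-en-1-one
Conditions: pyridinium chlorochromate [C5H5NH][CrO3Cl] (2.5 equiv), CH2Cl2, rt
Reagents that add atoms: pyridinium chlorochromate, [O-][Cr](=O)(=O)Cl.c1cc[nH+]cc1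
Why: Oxidative 1,3-transposition of a tertiary allylic alcohol (Babler–Dauben oxidation); the chromate ester undergoes a [3,3] shift and the transposed secondary chromate is oxidized, which places the carbonyl on the ring carbon next to the one bearing the side chain.

Step 11
Reactants: 15 3-methyl-6-[(2S)-6-methylhept-5-en-2-yl]cyclohex-2-en-1-one
Product: 17 5-methyl-2-[(2S)-6-methylhept-5-en-2-yl]phenol, via α′-phenylselanyl enone 16 (not isolated)
Conditions: LiN(i-Pr)2, THF, −78 °C; PhSeBr, −78 °C; then mCPBA (1.05 equiv), CH2Cl2, −78 °C; i-Pr2NH, −78 °C → rt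
Reagents that add atoms: none
Why: α′-Selenenylation of the kinetic cross-conjugated enolate and selenoxide syn-elimination toward the ring CH2 give a cyclohexa-2,5-dienone that tautomerizes to the phenol (S)-curcuphenol; the amine traps benzeneselenenic acid so that alkene and phenol are not attacked, and the side-chain stereocenter takes no part.

Step 12
Reactants: 9 2-bromo-5-methoxy-4-[(2S)-6-methylhept-5-en-2-yl]benzoic acid; 17 5-methyl-2-[(2S)-6-methylhept-5-en-2-yl]phenol
Product: 18 5-methyl-2-[(2S)-6-methylhept-5-en-2-yl]phenyl 2-bromo-5-methoxy-4-[(2S)-6-methylhept-5-en-2-yl]benzoate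
Conditions: DCC, DMAP (0.3 equiv), CH2Cl2, 0 °C → rt
Reagents that add atoms: none
Why: Steglich esterification (carbodiimide activation and acyl transfer through the N-acylpyridinium of DMAP) joins the hindered acid and phenol without free acid, which spares the trisubstituted alkenes.

Step 13
Reactants: 18 5-methyl-2-[(2S)-6-methylhept-5-en-2-yl]phenyl 2-bromo-5-methoxy-4-[(2S)-6-methylhept-5-en-2-yl]benzoate
Product: 19 8-methoxy-1-methyl-4,9-bis[(2S)-6-methylhept-5-en-2-yl]-6H-benzo[c]chromen-6-one
Conditions: Pd(OAc)2 (10 mol %), PPh3 (20 mol %), NaOAc (2 equiv), DMA, 130 °C, argon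
Reagents that add atoms: none
Why: Zerovalent palladium formed from Pd(OAc)2 and PPh3 inserts into the ring A C–Br bond ortho to the ester carbonyl, the arylpalladium acetate palladates the ring B C–H ortho to the ester oxygen by acetate-assisted concerted metalation–deprotonation, and reductive elimination from the seven-membered diarylpalladacycle forms the C3–C1′ bond. The closest known reaction type is the palladium-catalysed intramolecular dehydrohalogenative aryl–aryl coupling of aryl 2-halobenzoates to benzo[c]chromen-6-ones, which is established for twisted lactones with a bay substituent. The one ring closed is the six-membered lactone ring, completed by C–C bond formation between two sp2 carbons held in a 1,6 relation by the ester tether. No stereocenter is created, since the helically twisted lactone should equilibrate quickly about the bridged axis and the two (S) centers are remote from the reacting atoms. Site selectivity on ring B is needed and is secured because the tether reaches only the two positions ortho to oxygen and one of them carries the sec-alkyl chain, while on ring A the bromide fixes the site; Heck insertion into the trisubstituted alkenes would need medium rings and should not compete.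

Step 14
Reactants: 19 8-methoxy-1-methyl-4,9-bis[(2S)-6-methylhept-5-en-2-yl]-6H-benzo[c]chromen-6-one
Product: 20 2-[2-(hydroxymethyl)-4-methoxy-5-[(2S)-6-methylhept-5-en-2-yl]phenyl]-3-methyl-6-[(2S)-6-methylhept-5-en-2-yl]phenol
Conditions: LiAlH4, THF, 0 °C → rt; then H2O
Reagents that add atoms: none
Why: Hydride reduction of the aryl lactone cleaves the acyl–oxygen bond and reduces the carbonyl to the benzylic alcohol, releasing the ring B phenol and the open biaryl axis; the isolated alkenes are inert to LiAlH4.

Step 15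
Reactants: 20 2-[2-(hydroxymethyl)-4-methoxy-5-[(2S)-6-methylhept-5-en-2-yl]phenyl]-3-methyl-6-[(2S)-6-methylhept-5-en-2-yl]phenol
Product: 21 [5-methoxy-2-[2-methoxy-6-methyl-3-[(2S)-6-methylhept-5-en-2-yl]phenyl]-4-[(2S)-6-methylhept-5-en-2-yl]phenyl]methanol
Conditions: MeI, K2CO3, acetone, reflux
Reagents that add atoms: iodomethane, CI
Why: Williamson O-methylation; K2CO3 deprotonates only the phenol, so the benzylic alcohol stays free, and the capped phenol can no longer close a six-membered cyclic ether onto the benzylic carbon once that carbon is activated.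

Step 16
Reactants: 21 [5-methoxy-2-[2-methoxy-6-methyl-3-[(2S)-6-methylhept-5-en-2-yl]phenyl]-4-[(2S)-6-methylhept-5-en-2-yl]phenyl]methanol
Product: 22 1-(bromomethyl)-5-methoxy-2-[2-methoxy-6-methyl-3-[(2S)-6-methylhept-5-en-2-yl]phenyl]-4-[(2S)-6-methylhept-5-en-2-yl]benzene
Conditions: CBr4, PPh3, CH2Cl2, 0 °C; used directly
Reagents that add atoms: carbon tetrabromide, BrC(Br)(Br)Br
Why: Appel bromination converts the primary benzylic alcohol into the bromide under neutral conditions that the trisubstituted alkenes tolerate.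

Step 17
Reactants: 22 1-(bromomethyl)-5-methoxy-2-[2-methoxy-6-methyl-3-[(2S)-6-methylhept-5-en-2-yl]phenyl]-4-[(2S)-6-methylhept-5-en-2-yl]benzene
Product: 23 1-methoxy-4-[2-methoxy-6-methyl-3-[(2S)-6-methylhept-5-en-2-yl]phenyl]-5-methyl-2-[(2S)-6-methylhept-5-en-2-yl]benzene
Conditions: LiBHEt3, THF, 0 °C
Reagents that add atoms: none
Why: SN2 hydride displacement of the benzylic bromide by the trialkylborohydride turns the former lactone carbonyl carbon into the ring A C4 methyl group.

Step 18
Reactants: 23 1-methoxy-4-[2-methoxy-6-methyl-3-[(2S)-6-methylhept-5-en-2-yl]phenyl]-5-methyl-2-[(2S)-6-methylhept-5-en-2-yl]benzene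
Product: 24 2-[4-hydroxy-2-methyl-5-[(2S)-6-methylhept-5-en-2-yl]phenyl]-3-methyl-6-[(2S)-6-methylhept-5-en-2-yl]phenol (CNP0290341.1)
Conditions: NaSEt (excess), DMF, 140 °C; then 1 M HCl, 0 °C
Reagents that add atoms: none
Why: Nucleophilic (SN2 at methyl) O-demethylation of both aryl methyl ethers by ethanethiolate, a non-acidic method that should leave the trisubstituted alkenes and the benzylic stereocenters intact.

**Compound list**

1 | methyl 4-formyl-3-methoxybenzoate | COC(=O)c1ccc(C=O)c(OC)c1 | starting material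
2 | methyl 2-bromo-4-formyl-5-methoxybenzoate | COC(=O)c1cc(OC)c(C=O)cc1Br | intermediate
3 | methyl 2-bromo-4-ethenyl-5-methoxybenzoate | COC(=O)c1cc(OC)c(C=C)cc1Br | intermediate
4 | methyl 2-bromo-4-[(2S)-but-3-en-2-yl]-5-methoxybenzoate | COC(=O)c1cc(OC)c([C@@H](C)C=C)cc1Br | intermediate
5 | methyl 2-bromo-4-[(2S)-4-(9-borabicyclo[3.3.1]nonan-9-yl)butan-2-yl]-5-methoxybenzoate | COC(=O)c1cc(OC)c([C@@H](C)CCB2C3CCCC2CCC3)cc1Br | intermediate
6 | methyl 2-bromo-4-[(2S)-4-hydroxybutan-2-yl]-5-methoxybenzoate | COC(=O)c1cc(OC)c([C@@H](C)CCO)cc1Br | intermediate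
7 | methyl 2-bromo-5-methoxy-4-[(2S)-4-oxobutan-2-yl]benzoate | COC(=O)c1cc(OC)c([C@@H](C)CC=O)cc1Br | intermediate
8 | methyl 2-bromo-5-methoxy-4-[(2S)-6-methylhept-5-en-2-yl]benzoate | COC(=O)c1cc(OC)c([C@@H](C)CCC=C(C)C)cc1Br | intermediate
9 | 2-bromo-5-methoxy-4-[(2S)-6-methylhept-5-en-2-yl]benzoic acid | OC(=O)c1cc(OC)c([C@@H](C)CCC=C(C)C)cc1Br | intermediate
10 | (S)-citronellal, (3S)-3,7-dimethyloct-6-enal | CC(C)=CCC[C@H](C)CC=O | starting material
11 | methyl vinyl ketone, but-3-en-2-one | CC(=O)C=C | starting material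
12 | (3S)-3,7-dimethyl-2-(3-oxobutyl)oct-6-enal (both C2 epimers) | CC(C)=CCC[C@H](C)C(CCC(C)=O)C=O | intermediate
13 | 4-[(2S)-6-methylhept-5-en-2-yl]cyclohex-2-en-1-one (both C4 epimers) | CC(C)=CCC[C@H](C)C1CCC(=O)C=C1 | intermediate
14 | 1-methyl-4-[(2S)-6-methylhept-5-en-2-yl]cyclohex-2-en-1-ol (diastereomer mixture) | CC(C)=CCC[C@H](C)C1CCC(C)(O)C=C1 | intermediate
15 | 3-methyl-6-[(2S)-6-methylhept-5-en-2-yl]cyclohex-2-en-1-one (both C6 epimers) | CC(C)=CCC[C@H](C)C1CCC(C)=CC1=O | intermediate
16 | 3-methyl-6-[(2S)-6-methylhept-5-en-2-yl]-6-(phenylselanyl)cyclohex-2-en-1-one | CC(C)=CCC[C@H](C)C1([Se]c2ccccc2)CCC(C)=CC1=O | intermediate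
17 | (S)-curcuphenol, 5-methyl-2-[(2S)-6-methylhept-5-en-2-yl]phenol | CC(C)=CCC[C@H](C)c1ccc(C)cc1O | intermediate
18 | 5-methyl-2-[(2S)-6-methylhept-5-en-2-yl]phenyl 2-bromo-5-methoxy-4-[(2S)-6-methylhept-5-en-2-yl]benzoate | COc1cc(C(=O)Oc2cc(C)ccc2[C@@H](C)CCC=C(C)C)c(Br)cc1[C@@H](C)CCC=C(C)C | intermediate
19 | 8-methoxy-1-methyl-4,9-bis[(2S)-6-methylhept-5-en-2-yl]-6H-benzo[c]chromen-6-one | COc1cc2C(=O)Oc3c([C@@H](C)CCC=C(C)C)ccc(C)c3-c2cc1[C@@H](C)CCC=C(C)C | intermediate
20 | 2-[2-(hydroxymethyl)-4-methoxy-5-[(2S)-6-methylhept-5-en-2-yl]phenyl]-3-methyl-6-[(2S)-6-methylhept-5-en-2-yl]phenol | COc1cc(CO)c(-c2c(C)ccc([C@@H](C)CCC=C(C)C)c2O)cc1[C@@H](C)CCC=C(C)C | intermediate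
21 | [5-methoxy-2-[2-methoxy-6-methyl-3-[(2S)-6-methylhept-5-en-2-yl]phenyl]-4-[(2S)-6-methylhept-5-en-2-yl]phenyl]methanol | COc1cc(CO)c(-c2c(C)ccc([C@@H](C)CCC=C(C)C)c2OC)cc1[C@@H](C)CCC=C(C)C | intermediate
22 | 1-(bromomethyl)-5-methoxy-2-[2-methoxy-6-methyl-3-[(2S)-6-methylhept-5-en-2-yl]phenyl]-4-[(2S)-6-methylhept-5-en-2-yl]benzene | COc1cc(CBr)c(-c2c(C)ccc([C@@H](C)CCC=C(C)C)c2OC)cc1[C@@H](C)CCC=C(C)C | intermediate
23 | 1-methoxy-4-[2-methoxy-6-methyl-3-[(2S)-6-methylhept-5-en-2-yl]phenyl]-5-methyl-2-[(2S)-6-methylhept-5-en-2-yl]benzene | COc1cc(C)c(-c2c(C)ccc([C@@H](C)CCC=C(C)C)c2OC)cc1[C@@H](C)CCC=C(C)C | intermediate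
24 | 2-[4-hydroxy-2-methyl-5-[(2S)-6-methylhept-5-en-2-yl]phenyl]-3-methyl-6-[(2S)-6-methylhept-5-en-2-yl]phenol (CNP0290341.1) | CC(C)=CCC[C@H](C)c1cc(-c2c(C)ccc([C@@H](C)CCC=C(C)C)c2O)c(C)cc1O | target

**Step count**

Total: 18 steps. Longest linear sequence: 14 steps (steps 1–7, then 12–18); the ring B branch is 4 steps (8–11).

**Steps most likely to fail, with fallbacks**

1. Step 13 (C–H arylation). Palladation of the ring B C–H next to the methyl group may be slow, because the ester prefers the rotamer that holds the two arenes apart. Protodebromination of ring A or acetate cleavage of the aryl ester at 130 °C could then outrun cyclization. The fallback replaces the ester by an ether tether and sets out from 8 and 17. Ester 8 would be reduced with i-Bu2AlH (CH2Cl2, −78 → 0 °C) to the benzylic alcohol [2-bromo-5-methoxy-4-[(2S)-6-methylhept-5-en-2-yl]phenyl]methanol F1. Mitsunobu etherification of F1 with 17 (PPh3, DIAD, THF) should give the aryl benzyl ether 1-bromo-4-methoxy-5-[(2S)-6-methylhept-5-en-2-yl]-2-[[5-methyl-2-[(2S)-6-methylhept-5-en-2-yl]phenoxy]methyl]benzene F2. The ether has no rotamer bias against ring closure, and the same six-membered C–H arylation (Pd(OAc)2, PCy3·HBF4, K2CO3, DMA, 130 °C) should give 8-methoxy-1-methyl-4,9-bis[(2S)-6-methylhept-5-en-2-yl]-6H-benzo[c]chromene F3. Reductive cleavage of the benzylic C–O bond with lithium 4,4′-di-tert-butylbiphenylide (THF, −78 °C; then H2O) would give the ring A methyl and the ring B phenol at once, as 2-[4-methoxy-2-methyl-5-[(2S)-6-methylhept-5-en-2-yl]phenyl]-3-methyl-6-[(2S)-6-methylhept-5-en-2-yl]phenol F4. Demethylation of F4 under the conditions of step 18 comes back to the route at 24.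

2. Step 3 (hydrovinylation). The ester or the ortho methoxy group may bind the cationic nickel and slow the reaction. Enantioselectivity may be insufficient on this electron-poor ortho-substituted vinylarene, or the product alkene may isomerize into conjugation with the ring and lose the stereocenter. The fallback uses auxiliary control and sets out from 2. Wittig olefination of 2 with the stabilized ylide (4S)-4-phenyl-3-[(triphenylphosphoranylidene)acetyl]-1,3-oxazolidin-2-one (toluene, 80 °C) should give methyl 2-bromo-5-methoxy-4-[(1E)-3-oxo-3-[(4S)-2-oxo-4-phenyl-1,3-oxazolidin-3-yl]prop-1-en-1-yl]benzoate F5. MeMgBr with CuBr·SMe2 (THF, −40 °C) should add methyl to the magnesium-chelated s-cis imide from the face opposite the phenyl group, giving methyl 2-bromo-5-methoxy-4-[(2S)-4-oxo-4-[(4S)-2-oxo-4-phenyl-1,3-oxazolidin-3-yl]butan-2-yl]benzoate F6; a minor diastereomer would be removed by crystallization. Reductive removal of the auxiliary with NaBH4 in THF/H2O, which leaves the methyl benzoate, comes back to the route at 6.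

3. Step 11 (aromatization). The selenoxide may eliminate toward the side-chain methine instead of into the ring; the exocyclic dienone formed would aromatize with loss of the (S) center. Selenium electrophiles may also add to the trisubstituted alkene. The fallback avoids a leaving group on the substituted α′ carbon and sets out from 15. Soft enolization (Me3SiOTf, Et3N, CH2Cl2, 0 °C) should give the silyl dienol ether trimethyl[[3-methyl-6-[(2S)-6-methylhept-5-en-2-yl]cyclohexa-1,3-dien-1-yl]oxy]silane F7. Dehydrogenation of this cyclohexadiene with DDQ (1.0 equiv, 2,6-lutidine, CH2Cl2, 0 °C), by hydride abstraction from a ring CH2 and proton loss, should give the aryl silyl ether trimethyl[5-methyl-2-[(2S)-6-methylhept-5-en-2-yl]phenoxy]silane F8. Methanolysis (K2CO3, MeOH) comes back to the route at 17.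

**Further compounds**

F1 | step 13 | [2-bromo-5-methoxy-4-[(2S)-6-methylhept-5-en-2-yl]phenyl]methanol | OCc1cc(OC)c([C@@H](C)CCC=C(C)C)cc1Br
F2 | step 13 | 1-bromo-4-methoxy-5-[(2S)-6-methylhept-5-en-2-yl]-2-[[5-methyl-2-[(2S)-6-methylhept-5-en-2-yl]phenoxy]methyl]benzene | COc1cc(COc2cc(C)ccc2[C@@H](C)CCC=C(C)C)c(Br)cc1[C@@H](C)CCC=C(C)C
F3 | step 13 | 8-methoxy-1-methyl-4,9-bis[(2S)-6-methylhept-5-en-2-yl]-6H-benzo[c]chromene | COc1cc2COc3c([C@@H](C)CCC=C(C)C)ccc(C)c3-c2cc1[C@@H](C)CCC=C(C)C
F4 | step 13 | 2-[4-methoxy-2-methyl-5-[(2S)-6-methylhept-5-en-2-yl]phenyl]-3-methyl-6-[(2S)-6-methylhept-5-en-2-yl]phenol | COc1cc(C)c(-c2c(C)ccc([C@@H](C)CCC=C(C)C)c2O)cc1[C@@H](C)CCC=C(C)C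
F5 | step 3 | methyl 2-bromo-5-methoxy-4-[(1E)-3-oxo-3-[(4S)-2-oxo-4-phenyl-1,3-oxazolidin-3-yl]prop-1-en-1-yl]benzoate | COC(=O)c1cc(OC)c(/C=C/C(=O)N2[C@@H](c3ccccc3)COC2=O)cc1Br
F6 | step 3 | methyl 2-bromo-5-methoxy-4-[(2S)-4-oxo-4-[(4S)-2-oxo-4-phenyl-1,3-oxazolidin-3-yl]butan-2-yl]benzoate | COC(=O)c1cc(OC)c([C@@H](C)CC(=O)N2[C@@H](c3ccccc3)COC2=O)cc1Br
F7 | step 11 | trimethyl[[3-methyl-6-[(2S)-6-methylhept-5-en-2-yl]cyclohexa-1,3-dien-1-yl]oxy]silane | CC(C)=CCC[C@H](C)C1CC=C(C)C=C1O[Si](C)(C)C
F8 | step 11 | trimethyl[5-methyl-2-[(2S)-6-methylhept-5-en-2-yl]phenoxy]silane | CC(C)=CCC[C@H](C)c1ccc(C)cc1O[Si](C)(C)C
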